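**Assumptions**
- 2′,4′-Dihydroxy-6′-methoxyacetophenone is purchased.
- C-3′ of the chalcone, which lies between the 2′-OH and 4′-OH groups, is the preferred site for the key C–C bond formation, and C-5′ is the minor site.
- Only substrates and reagents that leave atoms in a product are numbered. Catalysts, bases and reagents that leave no atoms (DIBAL-H, NaIO4 and so on) appear only in the conditions.

**Retrosynthetic overview**
1. Global desilylation gives the target. No rings are formed, because all three arenes come pre-made.
2. The key disconnection is the C7 diarylmethine stereocentre, with both adjacent bonds made in one operation. A BINOL-catalysed three-component Petasis-type coupling joins helichrysetin (a 3′-C–H chalcone), 4-hydroxybenzaldehyde and a chiral (E)-alkenylboronic acid via an o-quinone methide. This sets C7 directly and keeps the E-alkene.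
3. Helichrysetin comes from Claisen–Schmidt condensation of 2′,4′-dihydroxy-6′-methoxyacetophenone with 4-hydroxybenzaldehyde.
4. The alkenylboronic acid comes from Brown asymmetric allylation, which sets C3 as (S). Cross-metathesis with vinyl-Bpin then gives the (E)-alkenyl-Bpin, which is hydrolysed.

---

**Step 1**
Reactants: 1 (methyl 3-(4-hydroxyphenyl)propanoate), 2 (TBSCl)
Product: 3 (methyl 3-(4-TBSO-phenyl)propanoate)
Conditions: TBSCl, imidazole, DMF, rt
Reagents that add atoms: TBSCl, CC(C)(C)[Si](C)(C)Cl
Why: Standard phenol silylation. The silyl group is removed by fluoride at the end, which avoids acid that could ionise the diarylallylic C7 centre.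

**Step 2**
Reactants: 3
Product: 4 (3-(4-TBSO-phenyl)propanal)
Conditions: DIBAL-H (1.05 equiv), CH2Cl2, −78 °C
Reagents that add atoms: none
Why: Partial ester reduction at low temperature stops at the aldehyde through the stable tetrahedral aluminium hemiacetal. The aryl silyl ether is untouched.

**Step 3**
Reactants: 4, 5 ((+)-B-allyldiisopinocampheylborane, made from (−)-α-pinene-derived Ipc2B–OMe and allylMgBr)
Product: 6 ((S)-1-(4-TBSO-phenyl)hex-5-en-3-ol)
Conditions: 5, Et2O, −78 °C; then NaBO3·4H2O, THF/H2O, rt
Reagents that add atoms: 5, C=CCB(C1CC2CC(C2(C)C)C1C)C1CC2CC(C2(C)C)C1C (Ipc stereochemistry not drawn; reagent from (−)-α-pinene)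
Why: Brown asymmetric allylboration goes through a chair Zimmerman–Traxler transition state with the aldehyde substituent equatorial. The (+)-reagent delivers allyl to the Re face, which gives the (S)-carbinol (C3). Perborate oxidation is milder than NaOH/H2O2 and spares the aryl silyl ether. The configuration is confirmed by Mosher analysis, and the pinene enantiomer is swapped if it is opposite.

**Step 4**
Reactants: 6, 7 (TBSOTf)
Product: 8 ((S)-bis-TBS ether of 6)
Conditions: TBSOTf, 2,6-lutidine, CH2Cl2, −78 → 0 °C
Reagents that add atoms: TBSOTf, CC(C)(C)[Si](C)(C)OS(=O)(=O)C(F)(F)F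
Why: Silylating the secondary alcohol stops it trapping the o-quinone methide in the key step. C3 is not touched.

**Step 5**
Reactants: 8, 9 (vinyl-Bpin)
Product: 10 ((S,E)-alkenyl-Bpin)
Conditions: vinyl-Bpin (3 equiv), Grubbs II (5 mol%), CH2Cl2, 40 °C
Reagents that add atoms: vinyl-Bpin, C=CB1OC(C)(C)C(C)(C)O1
Why: Cross-metathesis of a terminal alkene with vinyl-Bpin releases ethylene and gives the thermodynamic E-alkenylboronate.

**Step 6**
Reactants: 10
Product: 11 ((S,E)-alkenylboronic acid)
Conditions: NaIO4, NH4OAc, acetone/H2O, rt
Reagents that add atoms: water, O (its oxygen atoms become the B–OH groups of the product; the liberated pinacol is cleaved by periodate to acetone, which drives the reaction)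
Why: Periodate cleavage of the released pinacol drives hydrolysis of the pinacol boronate (Coutts-type deprotection) under near-neutral conditions. The free boronic acid exchanges readily with BINOL in the next step, and the silyl ethers survive.

**Step 7**
Reactants: 12 (2′,4′-dihydroxy-6′-methoxyacetophenone), 13 (4-hydroxybenzaldehyde)
Product: 14 (helichrysetin, (E)-2′,4,4′-trihydroxy-6′-methoxychalcone)
Conditions: 50% aq. KOH, EtOH, rt, 72 h; then HCl to pH 2
Reagents that add atoms: none beyond the listed reactants (the KOH and HCl leave no atoms in the product)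
Why: Claisen–Schmidt aldol condensation with dehydration gives the thermodynamic E-enone. The polyphenolate is slow to react but works with free phenols, and the 2′-OH···O=C hydrogen bond helps hold the product as the open chalcone after acidification.

**Step 8**
Reactants: 14, 13 (4-hydroxybenzaldehyde, 2 equiv), 11 (2 equiv)
Product: 15 ((3S,7R)-bis-TBS-epicalyxin B)
Conditions: (S)-3,3′-Br2-BINOL (20 mol%), toluene, 4 Å MS, 50 °C, 48 h
Reagents that add atoms: none beyond the listed reactants (the aryl group comes from 13 and the alkenyl group from 11; boron leaves as B(OH)3)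
Why: Proposed new method: the electron-rich C-3′ position of 14 (ortho to both the 2′-OH and 4′-OH) condenses with 4-hydroxybenzaldehyde, through a boronate-templated hydroxyalkylation and loss of water, to give an o-quinone methide. The BINOL-exchanged alkenylboronate then transfers its alkenyl group through a cyclic B–O-bound transition state to the exocyclic methine carbon. The closest known chemistry is BINOL-catalysed alkenylboronate addition to o-quinone methides, combined with Petasis-type phenol–aldehyde–boronic acid coupling. The catalyst face selectivity sets C7 as (R), and the alkene geometry is retained as E. The remote C3 centre should have little influence, and any minor C7 epimer is separable. The catalyst enantiomer is calibrated on a model substrate (12, 13 and a simple styrenylboronic acid) and switched if the opposite sense results.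

**Step 9**
Reactants: 15
Product: 16 (epicalyxin B)
Conditions: HF·pyridine, pyridine, THF, 0 °C → rt, 16 h
Reagents that add atoms: none
Why: Buffered fluoride removes the aryl and secondary silyl ethers under non-acidic, weakly basic conditions. This avoids ionisation of the diarylallylic C7 centre and avoids flavanone cyclisation. No stereocentre is touched.

---

**Compound list**

| No. | Name | SMILES | Role |
|---|---|---|---|
| 1 | Methyl 3-(4-hydroxyphenyl)propanoate | COC(=O)CCc1ccc(O)cc1 | starting material |
| 2 | TBSCl | CC(C)(C)[Si](C)(C)Cl | starting material |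
| 3 | Methyl 3-(4-TBSO-phenyl)propanoate | COC(=O)CCc1ccc(O[Si](C)(C)C(C)(C)C)cc1 | intermediate |
| 4 | 3-(4-TBSO-phenyl)propanal | O=CCCc1ccc(O[Si](C)(C)C(C)(C)C)cc1 | intermediate |
| 5 | (+)-B-Allyldiisopinocampheylborane (from (−)-α-pinene; pinane stereochemistry not drawn) | C=CCB(C1CC2CC(C2(C)C)C1C)C1CC2CC(C2(C)C)C1C | starting material |
| 6 | (S)-1-(4-TBSO-phenyl)hex-5-en-3-ol | C=CC[C@@H](O)CCc1ccc(O[Si](C)(C)C(C)(C)C)cc1 | intermediate |
| 7 | TBSOTf | CC(C)(C)[Si](C)(C)OS(=O)(=O)C(F)(F)F | starting material |
| 8 | (S)-Bis-TBS ether of 6 | C=CC[C@@H](O[Si](C)(C)C(C)(C)C)CCc1ccc(O[Si](C)(C)C(C)(C)C)cc1 | intermediate |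
| 9 | Vinylboronic acid pinacol ester | C=CB1OC(C)(C)C(C)(C)O1 | starting material |
| 10 | (S,E)-Alkenyl-Bpin | CC1(C)OB(OC1(C)C)/C=C/C[C@@H](O[Si](C)(C)C(C)(C)C)CCc1ccc(O[Si](C)(C)C(C)(C)C)cc1 | intermediate |
| 11 | (S,E)-Alkenylboronic acid | OB(O)/C=C/C[C@@H](O[Si](C)(C)C(C)(C)C)CCc1ccc(O[Si](C)(C)C(C)(C)C)cc1 | intermediate |
| 12 | 2′,4′-Dihydroxy-6′-methoxyacetophenone | COc1cc(O)cc(O)c1C(C)=O | starting material |
| 13 | 4-Hydroxybenzaldehyde | O=Cc1ccc(O)cc1 | starting material |
| 14 | Helichrysetin | COc1cc(O)cc(O)c1C(=O)/C=C/c1ccc(O)cc1 | intermediate |
| 15 | Bis-TBS-epicalyxin B | COc1cc(O)c([C@H](/C=C/C[C@@H](O[Si](C)(C)C(C)(C)C)CCc2ccc(O[Si](C)(C)C(C)(C)C)cc2)c2ccc(O)cc2)c(O)c1C(=O)/C=C/c1ccc(O)cc1 | intermediate |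
| 16 | Epicalyxin B | COc1cc(O)c([C@H](/C=C/C[C@@H](O)CCc2ccc(O)cc2)c2ccc(O)cc2)c(O)c1C(=O)/C=C/c1ccc(O)cc1 | target |

**Total steps:** 9.
**Longest linear sequence:** 8 steps (Steps 1–6, 8 and 9). Step 7 is a convergent branch.

**Three steps most likely to fail**
1. **Step 8, the three-component o-quinone methide alkenylation.** Risks are C-3′ versus C-5′ regioselectivity, bis-arylation, low ee with the polyphenolic substrate, and oxa-Michael cyclisation to the flavanone. Fallback: run the same coupling with an achiral Brønsted acid or boronate mediator to give both C7 epimers, then separate the (3S,7R) and (3S,7S) diastereomers by preparative HPLC. This replaces catalytic control with diastereomer separation.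
2. **Step 3, the Brown allylation.** Risks are cleavage of the aryl silyl ether during oxidative work-up and the wrong absolute sense. Fallback: make racemic 6 by allylMgBr addition to 4, then resolve it by lipase (CAL-B) acylation, which replaces asymmetric allylation with kinetic resolution.
3. **Step 7, the Claisen–Schmidt condensation with free phenols.** Risk is low yield from polyphenolate deactivation. Fallback: protect both components as MOM ethers, condense under mild base, then remove the MOM groups with acid. The acid step is harmless at this stage because there is no diarylallylic stereocentre yet.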